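At 80.0 min the two earlier runs have a common reading, and from it I have to say what stands at 2.0 h in the new flasks.

common to all: starting complex 0.10 M

| run | incoming ligand | remark | time |
|---|---|---|---|
| dawn | 0.61 equiv | run made earlier |  |
| spring | 1.5 equiv | run made earlier |  |
| south-west | 1.00 equiv |  | 2.0 h |
| west | 2.00 equiv |  | 2.0 h |
| south | 1.20 equiv |  | 2.0 h |

- dawn (time / min: complex with two exchanged / %, complex with three exchanged / %): 15.0: 1.9, 0.4; 30.0: 1.2, 0.7; 40.0: 4.1, 0.7; 60.0: 5.8, 0.5; 80.0: 6.8, 0.6
- spring (time / min: complex with two exchanged / %, complex with three exchanged / %): 6.00: 1.4, 0.2; 12.0: 3.5, 1.5; 20.0: 7.7, 0; 30.0: 12.4, 1.5; 50.0: 16.7, 1.3; 80.0: 23.7, 3.8

(each reading ± 1 percentage point)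



- which of these holds the largest part of the starting complex at the end of south-west (complex with two exchanged / starting complex / complex with one exchanged / complex with three exchanged)
- which of these holds the largest part of the starting complex at the end of west (complex with two exchanged / starting complex / complex with one exchanged / complex with three exchanged)
- which of these holds the largest part of the starting complex at the end of south (complex with two exchanged / starting complex / complex with one exchanged / complex with three exchanged)
- final complex with two exchanged in west, as a percentage of the starting complex charged

At that shared time, spring holds 23.7% of complex with two exchanged and dawn 6.8%. I compare the gain in that complex with the gain in ligand charge, taking the logarithm of each, and get 1.39. I carry this as the ligand power, the power to which the ligand ratio must be raised to give the ratio of complex with two exchanged at one time and one charge of starting complex. It is a reading, resting on two values each good to 1 percentage point.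

Two extreme flasks can be solved in the head. If complex with one exchanged passed on at once, complex with two exchanged would need one meeting with ligand and grow as the charge, so going from spring to west at 80.0 min gives 31.6%. If it simply waited for a second ligand, there would be two meetings and growth as the square, which gives 42.1%. The power read lies between these extremes, so my reckoning for west at 80.0 min is 35.3%. Spring read 16.7% at 50.0 min and 23.7% at 80.0 min, still climbing, so for west at 2.0 h I commit to a value above 35.3%.

The forecast reads the curves thus: “this looks like sequential second-order exchange with the first step fastest”. It gives 37% for west and names complex with one exchanged as largest in south-west, complex with one exchanged in west and complex with one exchanged in south.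

West ends at 38.2% of complex with two exchanged, the largest of the four asked; of the same four, starting complex is the largest in south-west at 34.4% and in south at 26.7%.

    starting complex + incoming ligand → leaving ligand + complex with one exchanged (k = 0.210 L mol⁻¹ min⁻¹)
    complex with one exchanged + incoming ligand → leaving ligand + complex with two exchanged (k = 0.190 L mol⁻¹ min⁻¹)
    complex with two exchanged + incoming ligand → leaving ligand + complex with three exchanged (k = 0.0170 L mol⁻¹ min⁻¹)
    complex with one exchanged → side product (k = 0.0200 min⁻¹)

In west at 0.288 h, complex with one exchanged goes on to complex with two exchanged at 1.4 times the rate at which it falls to side product. At 2.00 h in west it is made at half the rate at which it is used up, each step taken net, and it stands at 6.83%. At 80.0 min west's charge holds 34.9% of complex with two exchanged, where the ligand power gave 35.3%. Carried from west down to south's ligand, the power gives 18.8%, and south holds 20.2%.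

The data were generated by integration for substances that don't exist; the scatter is artificial.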